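## Retrosynthetic overview

1. The acetate and the methyl ketone are unmasked last from an acetonide-protected anti-1,2-diol; its methyl carbinol is the only bought stereocentre and is finally oxidised away.
2. Key disconnection: the bond between the furyl-ketone carbonyl and the quaternary ring carbon, made by a visible-light, carbene-catalysed decarboxylative radical acylation of a tertiary ring acid with 3-(furan-3-yl)propanoic acid.
3. The cyclohexane is not cyclised: it is a benzene ring hydrogenated all-cis under control of the lactone CH–O centre, then methylated at the lactone and ester α-carbons.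
4. The γ-lactone is the first ring made, on the arene, by syn-dihydroxylation of a Z-aryl allylic alcohol and lactonisation onto one of two equivalent ortho esters.
5. Arene and side chain are joined by Sonogashira coupling of a 2-bromoisophthalate with a four-carbon alkynol. Ring order: lactone, then carbocycle (from the arene); the furan is bought.

Assumption: the three compounds marked "starting material" in the compound list are taken as catalogue chemicals.
Locants follow 2-benzofuran-1(3H)-one numbering: C-1 lactone carbonyl, C-3 lactone CH–O, C-3a and C-7a ring fusion, C-4 the ring carbon next to C-3a.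

## Route

Step 1
Reactants: 1 dimethyl 2-bromobenzene-1,3-dicarboxylate; 2 (2R)-but-3-yn-2-ol
Product: 3 dimethyl 2-[(3R)-3-hydroxybut-1-yn-1-yl]benzene-1,3-dicarboxylate
Conditions: PdCl2(PPh3)2 (3 mol %), CuI (5 mol %), Et3N, DMF, 70 °C
Reagents that add atoms: none
Why: Sonogashira coupling; the C–Br bond flanked by two esters adds readily to palladium and the terminal alkyne couples without touching the bought carbinol centre.

Step 2
Reactants: 3 dimethyl 2-[(3R)-3-hydroxybut-1-yn-1-yl]benzene-1,3-dicarboxylate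
Product: 4 dimethyl 2-[(1Z,3R)-3-hydroxybut-1-en-1-yl]benzene-1,3-dicarboxylate
Conditions: H2 (1 atm), Pd/CaCO3 poisoned with Pb(OAc)2, quinoline, EtOAc, rt
Reagents that add atoms: none
Why: Lindlar semi-hydrogenation delivers both hydrogens syn and stops at the Z-alkene, the geometry needed for the relative configuration of the two carbinol carbons made next.

Step 3
Reactants: 4 dimethyl 2-[(1Z,3R)-3-hydroxybut-1-en-1-yl]benzene-1,3-dicarboxylate
Product: 6 methyl (3S)-3-[(1R,2R)-1,2-dihydroxypropyl]-1-oxo-1,3-dihydro-2-benzofuran-4-carboxylate, via triol 5 (not isolated)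
Conditions: K2OsO4·2H2O (5 mol %), NMO, acetone/H2O (5:1), 0 °C to rt; then TsOH (cat.), CH2Cl2, rt
Reagents that add atoms: N-methylmorpholine N-oxide C[N+]1([O-])CCOCC1; water O
Why: Upjohn dihydroxylation under Kishi's empirical rule: in the A(1,3)-minimised conformer of the Z-allylic alcohol OsO4 adds syn on the face anti to the hydroxyl, setting both new carbinol centres from the bought one, and the benzylic hydroxyl then lactonises onto either of the two equivalent ortho esters.

Step 4
Reactants: 6 methyl (3S)-3-[(1R,2R)-1,2-dihydroxypropyl]-1-oxo-1,3-dihydro-2-benzofuran-4-carboxylate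
Product: 7 methyl (3S)-1-oxo-3-[(4R,5R)-2,2,5-trimethyl-1,3-dioxolan-4-yl]-1,3-dihydro-2-benzofuran-4-carboxylate
Conditions: 2,2-dimethoxypropane, TsOH (cat.), acetone, rt
Reagents that add atoms: 2,2-dimethoxypropane COC(C)(C)OC
Why: Acetonide formation on the only 1,2-diol removes both free hydroxyls, which would otherwise lactonise onto the second ester or be alkylated in the steps that follow.

Step 5
Reactants: 7 methyl (3S)-1-oxo-3-[(4R,5R)-2,2,5-trimethyl-1,3-dioxolan-4-yl]-1,3-dihydro-2-benzofuran-4-carboxylate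
Product: 8 methyl (3S,3aR,4R,7aS)-1-oxo-3-[(4R,5R)-2,2,5-trimethyl-1,3-dioxolan-4-yl]octahydro-2-benzofuran-4-carboxylate
Conditions: H2 (60 bar), Rh/Al2O3 (5 wt % Rh), EtOAc, 40 °C
Reagents that add atoms: none
Why: Heterogeneous all-cis arene hydrogenation: the flat phthalide binds rhodium through the face opposite the dioxolane on C-3, so H-3a, H-4 and H-7a are delivered cis to H-3, which puts the side chain on the concave face of the cis-fused lactone as in the target.

Step 6
Reactants: 8 methyl (3S,3aR,4R,7aS)-1-oxo-3-[(4R,5R)-2,2,5-trimethyl-1,3-dioxolan-4-yl]octahydro-2-benzofuran-4-carboxylate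
Product: 9 methyl (3S,3aR,7aS)-4,7a-dimethyl-1-oxo-3-[(4R,5R)-2,2,5-trimethyl-1,3-dioxolan-4-yl]octahydro-2-benzofuran-4-carboxylate (both C-4 epimers)
Conditions: LiN(iPr)2 (2.5 equiv), THF/DMPU, −78 °C; MeI (5 equiv), −78 to −20 °C
Reagents that add atoms: iodomethane CI
Why: Double enolate alkylation: the ring-fusion lactone enolate can only be methylated on the convex face (cis-fused product, methyl cis to H-3a), while the C-4 ester enolate is methylated without useful control, which is harmless because that centre is reset in step 8.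

Step 7
Reactants: 9 methyl (3S,3aR,7aS)-4,7a-dimethyl-1-oxo-3-[(4R,5R)-2,2,5-trimethyl-1,3-dioxolan-4-yl]octahydro-2-benzofuran-4-carboxylate (both C-4 epimers)
Product: 10 (3S,3aR,7aS)-4,7a-dimethyl-1-oxo-3-[(4R,5R)-2,2,5-trimethyl-1,3-dioxolan-4-yl]octahydro-2-benzofuran-4-carboxylic acid (both C-4 epimers)
Conditions: LiI (5 equiv), pyridine, 115 °C; then cold 0.5 M HCl
Reagents that add atoms: none
Why: SN2 demethylation by iodide attacks the ester methyl carbon, so the quaternary α-centre does not slow it, and the lactone (secondary C–O) and acetonide are left intact.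

Step 8
Reactants: 10 (3S,3aR,7aS)-4,7a-dimethyl-1-oxo-3-[(4R,5R)-2,2,5-trimethyl-1,3-dioxolan-4-yl]octahydro-2-benzofuran-4-carboxylic acid (both C-4 epimers); 11 3-(furan-3-yl)propanoic acid
Product: 13 (3S,3aR,4S,7aS)-4-[3-(furan-3-yl)propanoyl]-4,7a-dimethyl-3-[(4R,5R)-2,2,5-trimethyl-1,3-dioxolan-4-yl]hexahydro-2-benzofuran-1(3H)-one, via acyl imidazole 12 (not isolated)
Conditions: 11, CDI, MeCN, rt, 1 h; then 10, Cs2CO3 (0.3 equiv), [Ir(dF(CF3)ppy)2(dtbbpy)]PF6 (2 mol %), 2-mesityl-6,7-dihydro-5H-pyrrolo[2,1-c][1,2,4]triazol-2-ium tetrafluoroborate (20 mol %), MeCN, blue LEDs (450 nm), rt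
Reagents that add atoms: none
Why: Proposed new method: a light-driven, carbene-catalysed cross-ketonisation of two free acids in which the photoexcited iridium complex oxidises the carboxylate of 10 (about +1.2 V vs SCE), CO2 is lost and both C-4 epimers collapse to one planar tertiary radical, while the reduced photocatalyst converts the acyl azolium formed from 12 and the triazolylidene into a persistent ketyl radical; radical–radical coupling then takes place on the ring face opposite the cis-fused lactone and its concave-face dioxolane, so the acyl group ends up trans to the C-3a–C-3 bond and the quaternary centre is set, after which the alkoxide expels the carbene; the closest known reaction types are carbene/photoredox radical acylation of acyl imidazoles with benzylic or α-amino radicals and the thermal carbene-catalysed decarboxylative coupling of tertiary N-acyloxyphthalimides with aldehydes, neither shown on a free unactivated tertiary acid nor used to set a quaternary stereocentre by substrate control.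

Step 9
Reactants: 13 (3S,3aR,4S,7aS)-4-[3-(furan-3-yl)propanoyl]-4,7a-dimethyl-3-[(4R,5R)-2,2,5-trimethyl-1,3-dioxolan-4-yl]hexahydro-2-benzofuran-1(3H)-one
Product: 14 (3S,3aR,4S,7aS)-3-[(1R,2R)-1,2-dihydroxypropyl]-4-[3-(furan-3-yl)propanoyl]-4,7a-dimethylhexahydro-2-benzofuran-1(3H)-one
Conditions: AcOH/H2O (4:1), 45 °C
Reagents that add atoms: none
Why: Acid-catalysed acetal hydrolysis removes the acetonide under conditions mild enough for the 3-alkylfuran, the ketone and the hindered lactone.

Step 10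
Reactants: 14 (3S,3aR,4S,7aS)-3-[(1R,2R)-1,2-dihydroxypropyl]-4-[3-(furan-3-yl)propanoyl]-4,7a-dimethylhexahydro-2-benzofuran-1(3H)-one
Product: 15 (3S,3aR,4S,7aS)-4-[3-(furan-3-yl)propanoyl]-3-[(1S)-1-hydroxy-2-oxopropyl]-4,7a-dimethylhexahydro-2-benzofuran-1(3H)-one
Conditions: [(neocuproine)Pd(OAc)]2(OTf)2 (5 mol %), 1,4-benzoquinone (1.5 equiv), MeCN/H2O (10:1), rt
Reagents that add atoms: none
Why: Chemoselective palladium-catalysed oxidation of a vicinal diol to an α-hydroxy ketone: β-hydride elimination from the chelated diolate occurs at the unhindered, more electron-rich methyl carbinol, which erases the bought stereocentre and leaves the hindered carbinol next to the lactone untouched.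

Step 11
Reactants: 15 (3S,3aR,4S,7aS)-4-[3-(furan-3-yl)propanoyl]-3-[(1S)-1-hydroxy-2-oxopropyl]-4,7a-dimethylhexahydro-2-benzofuran-1(3H)-one
Product: 16 (1S)-1-{(3S,3aR,4S,7aS)-4-[3-(furan-3-yl)propanoyl]-4,7a-dimethyl-1-oxooctahydro-2-benzofuran-3-yl}-2-oxopropyl acetate (CNP0170401.2)
Conditions: Ac2O, pyridine, CH2Cl2, 0 °C
Reagents that add atoms: acetic anhydride CC(=O)OC(C)=O
Why: Acetylation of the remaining secondary hydroxyl under weakly basic, cold conditions avoids enolisation or E1cB opening of the β-acyloxy ketone and gives the target.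

## Compound list

1 | dimethyl 2-bromobenzene-1,3-dicarboxylate | COC(=O)c1cccc(C(=O)OC)c1Br | starting material
2 | (2R)-but-3-yn-2-ol | C#C[C@@H](C)O | starting material
3 | dimethyl 2-[(3R)-3-hydroxybut-1-yn-1-yl]benzene-1,3-dicarboxylate | COC(=O)c1cccc(C(=O)OC)c1C#C[C@@H](C)O | intermediate
4 | dimethyl 2-[(1Z,3R)-3-hydroxybut-1-en-1-yl]benzene-1,3-dicarboxylate | COC(=O)c1cccc(C(=O)OC)c1/C=C\[C@@H](C)O | intermediate
5 | dimethyl 2-[(1S,2R,3R)-1,2,3-trihydroxybutyl]benzene-1,3-dicarboxylate | C[C@@H](O)[C@@H](O)[C@@H](O)c1c(C(=O)OC)cccc1C(=O)OC | intermediate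
6 | methyl (3S)-3-[(1R,2R)-1,2-dihydroxypropyl]-1-oxo-1,3-dihydro-2-benzofuran-4-carboxylate | C[C@@H](O)[C@@H](O)[C@H]1OC(=O)c2cccc(C(=O)OC)c12 | intermediate
7 | methyl (3S)-1-oxo-3-[(4R,5R)-2,2,5-trimethyl-1,3-dioxolan-4-yl]-1,3-dihydro-2-benzofuran-4-carboxylate | C[C@H]1OC(C)(C)O[C@H]1[C@H]2OC(=O)c3cccc(C(=O)OC)c23 | intermediate
8 | methyl (3S,3aR,4R,7aS)-1-oxo-3-[(4R,5R)-2,2,5-trimethyl-1,3-dioxolan-4-yl]octahydro-2-benzofuran-4-carboxylate (H-3, H-3a, H-4 and H-7a all cis) | C[C@H]1OC(C)(C)O[C@H]1[C@H]2OC(=O)[C@H]3CCC[C@@H](C(=O)OC)[C@@H]23 | intermediate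
9 | methyl (3S,3aR,7aS)-4,7a-dimethyl-1-oxo-3-[(4R,5R)-2,2,5-trimethyl-1,3-dioxolan-4-yl]octahydro-2-benzofuran-4-carboxylate, both C-4 epimers (C-4 left open in the SMILES on purpose) | C[C@H]1OC(C)(C)O[C@H]1[C@H]2OC(=O)[C@@]3(C)CCCC(C)(C(=O)OC)[C@@H]23 | intermediate
10 | (3S,3aR,7aS)-4,7a-dimethyl-1-oxo-3-[(4R,5R)-2,2,5-trimethyl-1,3-dioxolan-4-yl]octahydro-2-benzofuran-4-carboxylic acid, both C-4 epimers (C-4 left open in the SMILES on purpose) | C[C@H]1OC(C)(C)O[C@H]1[C@H]2OC(=O)[C@@]3(C)CCCC(C)(C(=O)O)[C@@H]23 | intermediate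
11 | 3-(furan-3-yl)propanoic acid | OC(=O)CCc1ccoc1 | starting material
12 | 1-[3-(furan-3-yl)propanoyl]-1H-imidazole | O=C(CCc1ccoc1)n1ccnc1 | intermediate
13 | (3S,3aR,4S,7aS)-4-[3-(furan-3-yl)propanoyl]-4,7a-dimethyl-3-[(4R,5R)-2,2,5-trimethyl-1,3-dioxolan-4-yl]hexahydro-2-benzofuran-1(3H)-one | C[C@H]1OC(C)(C)O[C@H]1[C@H]2OC(=O)[C@@]3(C)CCC[C@](C)(C(=O)CCc4ccoc4)[C@@H]23 | intermediate
14 | (3S,3aR,4S,7aS)-3-[(1R,2R)-1,2-dihydroxypropyl]-4-[3-(furan-3-yl)propanoyl]-4,7a-dimethylhexahydro-2-benzofuran-1(3H)-one | C[C@@H](O)[C@@H](O)[C@H]1OC(=O)[C@@]2(C)CCC[C@](C)(C(=O)CCc3ccoc3)[C@@H]12 | intermediate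
15 | (3S,3aR,4S,7aS)-4-[3-(furan-3-yl)propanoyl]-3-[(1S)-1-hydroxy-2-oxopropyl]-4,7a-dimethylhexahydro-2-benzofuran-1(3H)-one | CC(=O)[C@@H](O)[C@H]1OC(=O)[C@@]2(C)CCC[C@](C)(C(=O)CCc3ccoc3)[C@@H]12 | intermediate
16 | (1S)-1-{(3S,3aR,4S,7aS)-4-[3-(furan-3-yl)propanoyl]-4,7a-dimethyl-1-oxooctahydro-2-benzofuran-3-yl}-2-oxopropyl acetate (CNP0170401.2) | CC(=O)O[C@H](C(C)=O)[C@H]1OC(=O)[C@@]2(C)CCC[C@](C)(C(=O)CCc3ccoc3)[C@@H]12 | target

## Step count and risks

Total steps: 11. Longest linear sequence: 11 (from 1 or 2 to 16); 11 is used as bought.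

**Step 8 (the proposed coupling).** Risks are competing oxidation of the carbene, loss of the tertiary radical to alkene, and incomplete face selection at the new quaternary centre. The fallback sets out from 10 and uses known chemistry. Acid 10 is esterified with N-hydroxyphthalimide (N,N′-diisopropylcarbodiimide, DMAP) to the redox-active ester 1,3-dioxoisoindolin-2-yl (3S,3aS,7aS)-4,7a-dimethyl-1-oxo-3-[(4R,5R)-2,2,5-trimethyl-1,3-dioxolan-4-yl]octahydro-2-benzofuran-4-carboxylate F1. Separately, 12 (from 11 and CDI) is reduced with iBu2AlH at −78 °C to 3-(furan-3-yl)propanal F2. F1 and F2 are joined by the established carbene-catalysed decarboxylative radical coupling of aldehydes with tertiary N-acyloxyphthalimides (N-(2,6-diisopropylphenyl)thiazolium precatalyst, Cs2CO3, DMSO, 60 °C). This runs without light through the same tertiary radical and ketyl radical pair and comes back to the route at 13.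

**Step 5 (arene hydrogenation).** Face selection rests on a freely rotating dioxolane, and benzylic C–O hydrogenolysis or stalling at a tetrasubstituted alkene are possible. The fallback sets out from 6. Heating with catalytic TsOH in toluene (methanol distilled off) closes the side-chain hydroxyl next to C-3 onto the second ester. This gives the rigid aromatic bis-lactone (γ-lactone of 6 plus a six-membered lactone from the C-4 carboxyl to the side-chain oxygen, carrying a (1R)-1-hydroxyethyl group) F3, in which that carbinol carbon is locked out of the ring plane on the face opposite H-3. Hydrogenation (H2, Rh/Al2O3) can then only occur from the open face and gives the all-cis saturated bis-lactone F4. Camphorsulfonic acid in methanol/2,2-dimethoxypropane opens the more labile six-membered lactone to the methyl ester and traps the freed 1,2-diol as the acetonide, coming back to the route at 8.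

**Step 10 (regioselective diol oxidation).** The hindered carbinol may also be oxidised, or the hydroxy ketone may isomerise. The fallback sets out from 14 and differentiates the two hydroxyls by protection instead. TBSCl/imidazole at 0 °C silylates only the unhindered methyl carbinol to give (3S,3aR,4S,7aS)-3-[(1S,2R)-2-{[tert-butyl(dimethyl)silyl]oxy}-1-hydroxypropyl]-4-[3-(furan-3-yl)propanoyl]-4,7a-dimethylhexahydro-2-benzofuran-1(3H)-one F5. Ac2O/pyridine/DMAP gives the acetate (1S,2R)-2-{[tert-butyl(dimethyl)silyl]oxy}-1-{(3S,3aR,4S,7aS)-4-[3-(furan-3-yl)propanoyl]-4,7a-dimethyl-1-oxooctahydro-2-benzofuran-3-yl}propyl acetate F6. HF·pyridine frees the carbinol (1R,2R)-2-hydroxy-1-{(3S,3aR,4S,7aS)-4-[3-(furan-3-yl)propanoyl]-4,7a-dimethyl-1-oxooctahydro-2-benzofuran-3-yl}propyl acetate F7. Buffered Dess–Martin oxidation of F7 then comes back to the route at 16, bypassing 15.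

## Further compounds

F1 | step 8 | 1,3-dioxoisoindolin-2-yl (3S,3aS,7aS)-4,7a-dimethyl-1-oxo-3-[(4R,5R)-2,2,5-trimethyl-1,3-dioxolan-4-yl]octahydro-2-benzofuran-4-carboxylate (both C-4 epimers) | C[C@H]1OC(C)(C)O[C@H]1[C@H]2OC(=O)[C@@]3(C)CCCC(C)(C(=O)ON4C(=O)c5ccccc5C4=O)[C@@H]23
F2 | step 8 | 3-(furan-3-yl)propanal | O=CCCc1ccoc1
F3 | step 5 | aromatic bis-lactone of 6 (five-membered lactone at C-3 as in 6, six-membered lactone from the C-4 carboxyl to the side-chain oxygen, (1R)-1-hydroxyethyl group on that carbinol carbon) | C[C@@H](O)[C@H]1OC(=O)c2cccc3C(=O)O[C@H]1c23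
F4 | step 5 | all-cis hexahydro derivative of F3 (the three new ring hydrogens cis to H-3) | C[C@@H](O)[C@H]1OC(=O)[C@@H]2CCC[C@@H]3C(=O)O[C@H]1[C@H]23
F5 | step 10 | (3S,3aR,4S,7aS)-3-[(1S,2R)-2-{[tert-butyl(dimethyl)silyl]oxy}-1-hydroxypropyl]-4-[3-(furan-3-yl)propanoyl]-4,7a-dimethylhexahydro-2-benzofuran-1(3H)-one | C[C@@H](O[Si](C)(C)C(C)(C)C)[C@@H](O)[C@H]1OC(=O)[C@@]2(C)CCC[C@](C)(C(=O)CCc3ccoc3)[C@@H]12
F6 | step 10 | (1S,2R)-2-{[tert-butyl(dimethyl)silyl]oxy}-1-{(3S,3aR,4S,7aS)-4-[3-(furan-3-yl)propanoyl]-4,7a-dimethyl-1-oxooctahydro-2-benzofuran-3-yl}propyl acetate | C[C@@H](O[Si](C)(C)C(C)(C)C)[C@@H](OC(C)=O)[C@H]1OC(=O)[C@@]2(C)CCC[C@](C)(C(=O)CCc3ccoc3)[C@@H]12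
F7 | step 10 | (1R,2R)-2-hydroxy-1-{(3S,3aR,4S,7aS)-4-[3-(furan-3-yl)propanoyl]-4,7a-dimethyl-1-oxooctahydro-2-benzofuran-3-yl}propyl acetate | C[C@@H](O)[C@@H](OC(C)=O)[C@H]1OC(=O)[C@@]2(C)CCC[C@](C)(C(=O)CCc3ccoc3)[C@@H]12
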